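**Retrosynthetic overview**
- The target is the mono-alcohol of a C2-symmetric C40 diketone, so the last step is reduction of one of two equivalent carbonyls with axial hydride delivery.
- The diketone comes from a double Wittig reaction of two identical C15 keto-phosphonium salts with the C10 trienedial (bonds C11=C12 and C11'=C12').
- The C10 trienedial comes from furan: oxidative ring opening to cis-butenedial, then double Wittig with a C3 formyl ylide.
- The C15 unit comes from the key step: a one-pot enantioselective conjugate dienylation and α-methylation of prochiral 4,4-dimethylcyclohexa-2,5-dienone, which sets both ring stereocentres, followed by conjugate reduction of the remaining enone. The C5 dienyl donor is made from (E)-3-methylpent-2-en-4-yn-1-ol.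
- No ring is built: both six-membered rings enter preformed as the dienone and are finished before the polyene is joined.

Assumption: the (R,S,S)-phosphoramidite named in step 2 is taken to give the (5S) adduct (its antipode is used unchanged if the first run shows the opposite sense), and the dienone, the enynol and the formyl ylide are taken as catalogue compounds.

**Step 1**
Reactants: 1 (E)-3-methylpent-2-en-4-yn-1-ol
Product: 2 tert-butyldimethyl{[(E)-3-methylpent-2-en-4-yn-1-yl]oxy}silane
Conditions: TBSCl (1.1 equiv), imidazole (1.5 equiv), CH2Cl2, 0 °C → rt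
Reagents that add atoms: tert-butyldimethylsilyl chloride, CC(C)(C)[Si](C)(C)Cl
Why: Standard silylation of a primary alcohol, which masks the OH for the organometallic chemistry of step 2 and leaves the (E)-alkene untouched.

**Step 2**
Reactants: 2 tert-butyldimethyl{[(E)-3-methylpent-2-en-4-yn-1-yl]oxy}silane, 3 4,4-dimethylcyclohexa-2,5-dien-1-one
Product: 7 (5S,6S)-5-[(1E,3E)-5-(tert-butyldimethylsilyloxy)-3-methylpenta-1,3-dienyl]-4,4,6-trimethylcyclohex-2-en-1-one, via dienylzirconocene chloride 4 (not isolated), via dienyl(methyl)zinc 5 (not isolated), via methylzinc dienolate 6 (not isolated)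
Conditions: Cp2Zr(H)Cl (1.4 equiv), CH2Cl2, rt; Me2Zn (1.4 equiv), toluene, −65 °C; 3 (1.0 equiv), Cu(OTf)2 (5 mol%), (R)-BINOL-derived N,N-bis[(S)-1-phenylethyl]phosphoramidite (10 mol%), −30 °C; then MeI (5 equiv), HMPA (10 equiv), −30 → 0 °C
Reagents that add atoms: iodomethane, CI
Why: Proposed new method: syn-hydrozirconation of the terminal alkyne fixes the (E)-dienyl–metal bond, Me2Zn relays the dienyl group to zinc, and a chiral copper–phosphoramidite complex delivers it to one of the two enantiotopic faces of either β-carbon of the C2v-symmetric dienone (desymmetrising asymmetric conjugate addition; closest known reactions are copper/phosphoramidite additions of dialkylzincs to 4,4-disubstituted cyclohexadienones and copper-catalysed 1,4-additions of alkenylzirconocene-derived zinc reagents), after which the zinc dienolate, whose other α-carbon is vinylic and so cannot compete, is C-methylated in HMPA anti to the new C5 substituent to give the trans-5,6 pair.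

**Step 3**
Reactants: 7 (5S,6S)-5-[(1E,3E)-5-(tert-butyldimethylsilyloxy)-3-methylpenta-1,3-dienyl]-4,4,6-trimethylcyclohex-2-en-1-one
Product: 8 (2S,3S)-3-[(1E,3E)-5-(tert-butyldimethylsilyloxy)-3-methylpenta-1,3-dienyl]-2,4,4-trimethylcyclohexan-1-one
Conditions: [(Ph3P)CuH]6 (0.25 equiv), H2O (2 equiv), benzene, rt
Reagents that add atoms: none
Why: Copper hydride conjugate reduction (Stryker-type) saturates only the electron-poor enone C=C, leaves the isolated diene and the silyl ether alone, and is neutral, so the two stereocentres are not disturbed.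

**Step 4**
Reactants: 8 (2S,3S)-3-[(1E,3E)-5-(tert-butyldimethylsilyloxy)-3-methylpenta-1,3-dienyl]-2,4,4-trimethylcyclohexan-1-one
Product: 10 [(2E,4E)-3-methyl-5-[(1S,2S)-2,6,6-trimethyl-3-oxocyclohexyl]penta-2,4-dienyl]triphenylphosphonium bromide, via free dienol 9 (not isolated)
Conditions: PPh3·HBr (1.05 equiv), MeOH, 0 °C → rt; recrystallise (EtOAc/MeOH)
Reagents that add atoms: triphenylphosphine hydrobromide, Br.c1ccc(cc1)P(c1ccccc1)c1ccccc1
Why: Acidic methanolysis frees the allylic alcohol, which ionises to a pentadienyl cation that PPh3 captures at the unhindered primary terminus under thermodynamic control (SN1-type allylic phosphonium salt formation, as for retinyl-type salts); the α-methyl centre is already in its more stable trans arrangement and the crystalline salt allows the enantiomeric purity to be raised.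

**Step 5**
Reactants: 11 furan, 12 2-(triphenylphosphoranylidene)propanal
Product: 15 (2E,4E,6E)-2,7-dimethylocta-2,4,6-trienedial, via cis-butenedial 13 (not isolated), via 4Z-trienedial 14 (not isolated)
Conditions: dimethyldioxirane (1.0 equiv, acetone), 11 (1.2 equiv), −20 → 0 °C; then 12 (2.2 equiv), CH2Cl2, rt → 40 °C; then I2 (2 mol%), CH2Cl2, daylight, rt
Reagents that add atoms: dimethyldioxirane, CC1(C)OO1
Why: Oxidative dearomatisation of furan (epoxidation and ring opening) gives cis-butenedial cleanly, the stabilised formyl ylide olefinates both reactive aldehydes E-selectively (Wittig reaction) and stops there because α-methyl enals are far less electrophilic, and iodine isomerises the central cis bond to the all-trans dial.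

**Step 6**
Reactants: 10 [(2E,4E)-3-methyl-5-[(1S,2S)-2,6,6-trimethyl-3-oxocyclohexyl]penta-2,4-dienyl]triphenylphosphonium bromide (2.2 equiv), 15 (2E,4E,6E)-2,7-dimethylocta-2,4,6-trienedial
Product: 18 (5S,6S,5'S,6'S)-5,6,5',6'-tetrahydro-β,β-carotene-4,4'-dione, via dienylidene phosphorane 16 (not isolated), via C25 keto aldehyde 17 (not isolated)
Conditions: NaOMe (2.3 equiv), MeOH/CH2Cl2, 0 °C → rt; then n-heptane, reflux, N2, dark
Reagents that add atoms: none
Why: Double Wittig olefination in which the semi-stabilised allylic ylide reacts with the aldehyde groups much faster than with the hindered ring ketones, the minor cis isomers at the new 11,12 bonds are equilibrated to all-trans on heating, and no stereocentre is touched (the only epimerisable centre, C5, is already trans).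

**Step 7**
Reactants: 18 (5S,6S,5'S,6'S)-5,6,5',6'-tetrahydro-β,β-carotene-4,4'-dione
Product: 19 (4S,5S,6S,5'S,6'S)-4-hydroxy-5,6,5',6'-tetrahydro-β,β-caroten-4'-one (CNP0107241.1)
Conditions: NaBH4 (0.3 equiv), CeCl3·7H2O (1 equiv), THF/MeOH, −40 °C, quench at about 50% conversion; chromatography; recovered 18 recycled
Reagents that add atoms: none
Why: The two carbonyls are related by the C2 axis, so reduction of either gives the same mono-alcohol (statistical symmetry-breaking mono-reduction), and the small hydride attacks the chair axially, past only axial hydrogens at C2 and C6, to give the equatorial 4-OH trans to the 5-methyl group, which is the (4S) centre.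

**Compound list**
1 | (E)-3-methylpent-2-en-4-yn-1-ol | OC/C=C(C)/C#C | starting material
2 | tert-butyldimethyl{[(E)-3-methylpent-2-en-4-yn-1-yl]oxy}silane | CC(C)(C)[Si](C)(C)OC/C=C(C)/C#C | intermediate
3 | 4,4-dimethylcyclohexa-2,5-dien-1-one | CC1(C)C=CC(=O)C=C1 | starting material
4 | chlorobis(cyclopentadienyl)[(1E,3E)-5-(tert-butyldimethylsilyloxy)-3-methylpenta-1,3-dienyl]zirconium (formed in situ) | CC(C)(C)[Si](C)(C)OC/C=C(C)/C=C/[Zr](Cl)(C1C=CC=C1)C1C=CC=C1 | intermediate
5 | [(1E,3E)-5-(tert-butyldimethylsilyloxy)-3-methylpenta-1,3-dienyl](methyl)zinc (formed in situ) | CC(C)(C)[Si](C)(C)OC/C=C(C)/C=C/[Zn]C | intermediate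
6 | methylzinc (3S)-3-[(1E,3E)-5-(tert-butyldimethylsilyloxy)-3-methylpenta-1,3-dienyl]-4,4-dimethylcyclohexa-1,5-dien-1-olate (formed in situ) | CC(C)(C)[Si](C)(C)OC/C=C(C)/C=C/[C@H]1C=C(O[Zn]C)C=CC1(C)C | intermediate
7 | (5S,6S)-5-[(1E,3E)-5-(tert-butyldimethylsilyloxy)-3-methylpenta-1,3-dienyl]-4,4,6-trimethylcyclohex-2-en-1-one | CC(C)(C)[Si](C)(C)OC/C=C(C)/C=C/[C@H]1[C@H](C)C(=O)C=CC1(C)C | intermediate
8 | (2S,3S)-3-[(1E,3E)-5-(tert-butyldimethylsilyloxy)-3-methylpenta-1,3-dienyl]-2,4,4-trimethylcyclohexan-1-one | CC(C)(C)[Si](C)(C)OC/C=C(C)/C=C/[C@H]1[C@H](C)C(=O)CCC1(C)C | intermediate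
9 | (2S,3S)-3-[(1E,3E)-5-hydroxy-3-methylpenta-1,3-dienyl]-2,4,4-trimethylcyclohexan-1-one (formed in situ) | OC/C=C(C)/C=C/[C@H]1[C@H](C)C(=O)CCC1(C)C | intermediate
10 | [(2E,4E)-3-methyl-5-[(1S,2S)-2,6,6-trimethyl-3-oxocyclohexyl]penta-2,4-dienyl]triphenylphosphonium bromide | [Br-].c1ccccc1[P+](c1ccccc1)(c1ccccc1)C/C=C(C)/C=C/[C@H]1[C@H](C)C(=O)CCC1(C)C | intermediate
11 | furan | c1ccoc1 | starting material
12 | 2-(triphenylphosphoranylidene)propanal | CC(C=O)=P(c1ccccc1)(c1ccccc1)c1ccccc1 | starting material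
13 | (Z)-but-2-enedial (formed in situ) | O=C/C=C\C=O | intermediate
14 | (2E,4Z,6E)-2,7-dimethylocta-2,4,6-trienedial (formed in situ) | O=C/C(C)=C/C=C\C=C(C)\C=O | intermediate
15 | (2E,4E,6E)-2,7-dimethylocta-2,4,6-trienedial | O=C/C(C)=C/C=C/C=C(C)/C=O | intermediate
16 | (2S,3S)-2,4,4-trimethyl-3-[(1E,3E)-3-methyl-5-(triphenylphosphoranylidene)penta-1,3-dienyl]cyclohexan-1-one (formed in situ) | c1ccccc1P(c1ccccc1)(c1ccccc1)=C/C=C(C)/C=C/[C@H]1[C@H](C)C(=O)CCC1(C)C | intermediate
17 | (2E,4E,6E,8E,10E,12E)-2,7,11-trimethyl-13-[(1S,2S)-2,6,6-trimethyl-3-oxocyclohexyl]trideca-2,4,6,8,10,12-hexaenal (formed in situ) | O=C/C(C)=C/C=C/C=C(C)/C=C/C=C(C)/C=C/[C@H]1[C@H](C)C(=O)CCC1(C)C | intermediate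
18 | (5S,6S,5'S,6'S)-5,6,5',6'-tetrahydro-β,β-carotene-4,4'-dione | CC(/C=C/C=C(C)/C=C/[C@H]1[C@H](C)C(=O)CCC1(C)C)=C\C=C\C=C(C)\C=C\C=C(C)\C=C\[C@H]1[C@H](C)C(=O)CCC1(C)C | intermediate
19 | (4S,5S,6S,5'S,6'S)-4-hydroxy-5,6,5',6'-tetrahydro-β,β-caroten-4'-one | CC(/C=C/C=C(C)/C=C/[C@H]1[C@H](C)[C@@H](O)CCC1(C)C)=C\C=C\C=C(C)\C=C\C=C(C)\C=C\[C@H]1[C@H](C)C(=O)CCC1(C)C | target

**Step count**
Total: 7 steps. Longest linear sequence: 6 steps (1 → 2 → 7 → 8 → 10 → 18 → 19); the furan branch joins at step 6.

**Three steps most likely to fail, with fallbacks**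

Step 2 (transfer of a dienyl group from a mixed zinc reagent with high enantioselectivity, and C-methylation of a zinc enolate, are both unproven in this combination). The fallback sets out from 2 and 3 and comes back at 7. Compound 2 is hydroborated with pinacolborane (Cp2Zr(H)Cl 5 mol%, Et3N, 60 °C) to the (1E,3E)-dienyl pinacolboronate F1. A rhodium catalyst from [RhCl(C2H4)2]2 and the appropriate BINAP enantiomer (KOH, dioxane/H2O, 50 °C) adds the dienyl group of F1 to 3 and gives, after isolation, (R)-5-dienyl-4,4-dimethylcyclohex-2-en-1-one F2. F2 has the same spatial arrangement as 7; the descriptor changes only because the neighbouring carbon is now CH2. LiN(iPr)2 in THF at −78 °C converts F2 into the lithium dienolate F3, the only enolate that can form, and MeI methylates it anti to the dienyl group to give 7.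

Step 5 (the volatile, very reactive cis-butenedial may oligomerise or be over-olefinated in the one-pot sequence). The fallback sets out from 11 and comes back at 15. Furan is methoxylated with Br2 in MeOH (Na2CO3, −5 °C) to 2,5-dimethoxy-2,5-dihydrofuran F4. Acidic methanol opens F4 to (E)-1,1,4,4-tetramethoxybut-2-ene F5. BF3·OEt2-catalysed double enol-ether condensation of F5 with 1-methoxyprop-1-ene gives 1,1,3,6,8,8-hexamethoxy-2,7-dimethyloct-4-ene F6. Heating F6 in aqueous AcOH with NaOAc hydrolyses both acetals and eliminates methanol to give 15.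

Step 7 (at most about half of the material can be the mono-alcohol per pass, and the three polyenes and the minor C4 epimer must be separated). The fallback sets out from 10 and comes back at 19. Part of salt 10 is reduced with NaBH4/CeCl3·7H2O in MeOH at −40 °C to the hydroxy phosphonium salt F7, from which the minor axial-alcohol epimer is removed by recrystallisation. NaOMe converts F7 into the hydroxy phosphorane F8, which reacts with an excess (3 equiv) of dial 15 to give the C25 hydroxy aldehyde F9. A second Wittig reaction of F9 with phosphorane 16, generated from 10 and NaOMe, followed by thermal isomerisation, gives 19 directly without a statistical step.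

**Further compounds**
F1 | step 2 | tert-butyldimethyl{[(2E,4E)-3-methyl-5-(4,4,5,5-tetramethyl-1,3,2-dioxaborolan-2-yl)penta-2,4-dienyl]oxy}silane | CC(C)(C)[Si](C)(C)OC/C=C(C)/C=C/B1OC(C)(C)C(C)(C)O1
F2 | step 2 | (R)-5-[(1E,3E)-5-(tert-butyldimethylsilyloxy)-3-methylpenta-1,3-dienyl]-4,4-dimethylcyclohex-2-en-1-one | CC(C)(C)[Si](C)(C)OC/C=C(C)/C=C/[C@H]1CC(=O)C=CC1(C)C
F3 | step 2 | lithium (3S)-3-[(1E,3E)-5-(tert-butyldimethylsilyloxy)-3-methylpenta-1,3-dienyl]-4,4-dimethylcyclohexa-1,5-dien-1-olate | CC(C)(C)[Si](C)(C)OC/C=C(C)/C=C/[C@H]1C=C(O[Li])C=CC1(C)C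
F4 | step 5 | 2,5-dimethoxy-2,5-dihydrofuran (cis/trans mixture) | COC1C=CC(OC)O1
F5 | step 5 | (E)-1,1,4,4-tetramethoxybut-2-ene | COC(OC)/C=C/C(OC)OC
F6 | step 5 | (E)-1,1,3,6,8,8-hexamethoxy-2,7-dimethyloct-4-ene (diastereomer mixture) | COC(OC)C(C)C(OC)/C=C/C(OC)C(C)C(OC)OC
F7 | step 7 | [(2E,4E)-5-[(1S,2S,3S)-3-hydroxy-2,6,6-trimethylcyclohexyl]-3-methylpenta-2,4-dienyl]triphenylphosphonium bromide | [Br-].c1ccccc1[P+](c1ccccc1)(c1ccccc1)C/C=C(C)/C=C/[C@H]1[C@H](C)[C@@H](O)CCC1(C)C
F8 | step 7 | (1S,2S,3S)-2,4,4-trimethyl-3-[(1E,3E)-3-methyl-5-(triphenylphosphoranylidene)penta-1,3-dienyl]cyclohexan-1-ol | c1ccccc1P(c1ccccc1)(c1ccccc1)=C/C=C(C)/C=C/[C@H]1[C@H](C)[C@@H](O)CCC1(C)C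
F9 | step 7 | (2E,4E,6E,8E,10E,12E)-13-[(1S,2S,3S)-3-hydroxy-2,6,6-trimethylcyclohexyl]-2,7,11-trimethyltrideca-2,4,6,8,10,12-hexaenal | O=C/C(C)=C/C=C/C=C(C)/C=C/C=C(C)/C=C/[C@H]1[C@H](C)[C@@H](O)CCC1(C)C
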